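**Retrosynthetic overview**
1. The lactone ring closes last (C16–OH onto the C15 ester on global desilylation). C13–C14 comes from a silyl ketene acetal adding to the cyclic peroxycarbenium ion of a 3-methoxy-1,2-dioxane, which sets C13.
2. The 1,2-dioxane ring forms when a C13 bis(hydroperoxide) opens an 8α,9α-epoxide at C9 with inversion (peroxide β, C11 α). The resulting 8α-OH is dehydrated to the 8(17)-methylene.
3. Key C9–C11 bond: palladium-catalysed coupling of a C9 enol triflate with the ketone homoenolate released from a cyclopropanol (C11 is the β-carbon of the C13 ketone, C9 a former ketone carbon).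
4. Decalin: ring A is annulated onto 2-methylcyclohexane-1,3-dione (ring B) by an enantioselective Robinson annulation; C4 is set by deconjugative methylation; C2, C5 and C6 by one double hydroboration.
5. Ring order: B (purchased) → A → 1,2-dioxane → lactone.

Assumption: labdane numbering is used for all intermediates (C17 on C8, C18 = 4α-CH3, C19 = 4β-carbon, C20 = 10β-CH3, α = face opposite C20; TBS = tert-butyldimethylsilyl, Tf = trifluoromethanesulfonyl), and compounds 2 and 14 are bought.

**Route**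

Step 1
Reactants: 1 2-methylcyclohexane-1,3-dione; 2 methyl 5-methoxy-3-oxopentanoate
Product: 5 methyl (4aS)-4a-methyl-2,5-dioxo-2,3,4,4a,5,6,7,8-octahydronaphthalene-1-carboxylate, via methyl 3-oxopent-4-enoate 3 (not isolated), via triketone Michael adduct 4 (not isolated)
Conditions: Et3N (1 equiv), MeCN, 40 °C; evaporate; then L-phenylalanine (1 equiv), (1S)-(+)-camphorsulfonic acid (0.5 equiv), DMF, 50 °C; recrystallise
Reagents that add atoms: none
Why: Robinson annulation in which 2 loses methanol to give Nazarov's reagent 3, dione 1 adds to it (Michael), and an amino-acid-catalysed intramolecular Knoevenagel/aldol condensation of the prochiral triketone 4 (Hajos–Parrish–Eder–Sauer–Wiechert type) closes ring A and sets C10 as (S), the sense L-amino acids give for the Wieland–Miescher ketone.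

Step 2
Reactants: 5 enone keto ester
Product: 6 diketo ester (3,9-dioxo; 5-ene; 4α-CH3; 4β-CO2Me; 8-CH3 as both epimers; 10β-CH3)
Conditions: NaH (1.0 equiv), THF, 0 °C; LiN(iPr)2 (1.1 equiv), −78 °C; MeI (3 equiv), −78 °C → rt
Reagents that add atoms: iodomethane (CI)
Why: NaH gives the extended dienolate of the alkylidene β-keto ester, so the second base can only enolise the C9 ketone toward C8, and MeI then performs a deconjugative α-alkylation at C4 anti to the angular methyl (CH3 α, ester β, alkene moved to C5=C6) plus a simple enolate alkylation at C8.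

Step 3
Reactants: 6 diketo ester
Product: 7 C3 enol triflate (3-OTf; 2,5-diene; 9-ketone; rest as in 6)
Conditions: KN(SiMe3)2 (1.05 equiv), THF, −78 °C; PhNTf2
Reagents that add atoms: N-phenylbis(trifluoromethanesulfonimide) (O=S(=O)(N(c1ccccc1)S(=O)(=O)C(F)(F)F)C(F)(F)F)
Why: Kinetic enolisation with a hindered amide removes a C2 methylene proton in preference to the tertiary C8–H, and O-sulfonylation gives the enol triflate (enol triflate formation).

Step 4
Reactants: 7 C3 enol triflate
Product: 8 2,5-diene 9-ketone ester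
Conditions: Pd(OAc)2 (5 mol %), PPh3, Bu3N, HCO2H, DMF, 60 °C
Reagents that add atoms: none
Why: Palladium-catalysed formate reduction of an enol triflate (oxidative addition, formate decarboxylation, C–H reductive elimination) removes the C3 oxygen and leaves the C2=C3 alkene, with ketone, ester and C5=C6 untouched.

Step 5
Reactants: 8 2,5-diene 9-ketone ester
Product: 9 2,5,8-triene C9 enol triflate ester
Conditions: KN(SiMe3)2 (1.3 equiv), THF, −78 → 0 °C; PhNTf2, → rt
Reagents that add atoms: N-phenylbis(trifluoromethanesulfonimide) (O=S(=O)(N(c1ccccc1)S(=O)(=O)C(F)(F)F)C(F)(F)F)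
Why: C10 is quaternary, so the C9 ketone can enolise only toward C8; triflation gives the tetrasubstituted enol triflate, which masks C9 through the hydride steps and activates it for the coupling (the C8 epimers converge).

Step 6
Reactants: 9 triene enol triflate ester
Product: 11 2α,6α-diol ester (5α-H), via bis(alkylborane) adduct 10 (not isolated)
Conditions: BH3·THF (6 equiv), THF, 0 °C → rt; then 30% H2O2, pH 7 phosphate buffer, 0 °C → rt
Reagents that add atoms: borane–tetrahydrofuran ([BH3-][O+]1CCCC1); hydrogen peroxide (OO)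
Why: Hydroboration–oxidation in which borane adds from the α face (the β face is blocked by the axial C10 methyl and the axial C4 ester) with boron on the less hindered carbon of each alkene (C2 rather than neopentyl C3, C6 rather than C5), so stereoretentive oxidation gives 2α-OH, 6α-OH and the trans ring fusion (5α-H); the electron-poor tetrasubstituted enol triflate and the hindered ester do not react.

Step 7
Reactants: 11 diol ester
Product: 12 2α,6α,19-triol enol triflate
Conditions: iBu2AlH (6 equiv), CH2Cl2, −78 → 0 °C; aq. potassium sodium tartrate work-up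
Reagents that add atoms: none
Why: Hydride reduction of the neopentyl ester to the C19 primary alcohol; enol triflates tolerate iBu2AlH at low temperature.

Step 8
Reactants: 12 triol enol triflate
Product: 13 tris-TBS ether enol triflate
Conditions: TBSOTf (4 equiv), 2,6-lutidine, CH2Cl2, −78 → 0 °C
Reagents that add atoms: tert-butyldimethylsilyl triflate (CC(C)(C)[Si](C)(C)OS(=O)(=O)C(F)(F)F)
Why: Silyl ether formation with the reactive silyl triflate protects all three alcohols, including the hindered 6α-OH, as groups that fluoride removes at the end without base.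

Step 9
Reactants: 14 methyl 2-((tert-butyldimethylsilyl)oxy)acetate
Product: 15 1-(((tert-butyldimethylsilyl)oxy)methyl)cyclopropan-1-ol
Conditions: EtMgBr (2.4 equiv), Ti(OiPr)4 (0.2 equiv), THF, 0 °C → rt
Reagents that add atoms: ethylmagnesium bromide (CC[Mg]Br)
Why: Kulinkovich cyclopropanation, in which the titanacyclopropane formed from two ethyl groups adds twice to the ester carbonyl.

Step 10
Reactants: 13 tris-TBS ether enol triflate; 15 cyclopropanol
Product: 16 8-ene 13-ketone (C9–CH2CH2–C(=O)–CH2OTBS side chain; 2α,6α,19-tris-OTBS)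
Conditions: Pd(OAc)2 (10 mol %), XPhos (20 mol %), Cs2CO3 (2 equiv), toluene, 80 °C
Reagents that add atoms: none
Why: Proposed new method: zerovalent palladium inserts into the C9–OTf bond, the caesium cyclopropoxide displaces triflate on divalent palladium, strain-driven β-carbon elimination gives a chelated palladium homoenolate, and the bulky biaryl phosphine makes C(sp2)–C(sp3) reductive elimination faster than β-hydride loss, so C11 (the β-carbon of the C13 ketone) is joined to the former ketone carbon C9; the closest known reactions are the palladium-catalysed ring-opening arylation of cyclopropanols and the palladium-catalysed coupling of zinc ester homoenolates with enol triflates, neither yet shown on a tetrasubstituted, doubly neopentyl enol triflate.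

Step 11
Reactants: 16 8-ene 13-ketone
Product: 17 13,13-bis(hydroperoxide)
Conditions: 50% aq. H2O2 (8 equiv), camphorsulfonic acid (10 mol %), MeCN, rt
Reagents that add atoms: hydrogen peroxide (OO)
Why: Acid-catalysed peroxyacetalisation of the unhindered, α-oxygen-activated ketone to the geminal dihydroperoxide; with no metal present the hindered alkene is not epoxidised.

Step 12
Reactants: 17 13,13-bis(hydroperoxide)
Product: 20 13-methoxy-9β,13-epidioxy-8α-ol (3-methoxy-1,2-dioxane; C13 anomers), via 8α,9α-epoxide 18 (not isolated), via 3-hydroperoxy-1,2-dioxane 19 (not isolated)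
Conditions: mCPBA (1.2 equiv), NaHCO3, CH2Cl2, 0 °C; then PPTS (0.2 equiv), CH2Cl2–MeOH 5:1, 0 °C → rt
Reagents that add atoms: 3-chloroperoxybenzoic acid (OOC(=O)c1cccc(Cl)c1); methanol (CO)
Why: Prilezhaev epoxidation of the only alkene occurs on the α face (anti to the axial C10 methyl), acid then triggers the 6-exo opening of the epoxide at C9 by a hydroperoxide oxygen with inversion (the tether cannot reach C8), which sets C9 with the peroxide β and C11 α and leaves 8α-OH, and the remaining anomeric OOH is exchanged for OMe by acid-catalysed peroxyketal exchange.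

Step 13
Reactants: 20 13-methoxy-9β,13-epidioxy-8α-ol
Product: 21 13-methoxy-9β,13-epidioxy-8(17)-ene (C13 anomers)
Conditions: Burgess reagent (2 equiv), toluene, 50 °C
Reagents that add atoms: none
Why: Burgess dehydration is a syn-elimination, and the equatorial 8α-sulfamate has a syn-coplanar hydrogen only on the freely rotating C17 methyl (C9 has none, the C7 hydrogens are gauche), so the exocyclic 8(17)-alkene forms.

Step 14
Reactants: 21 13-methoxy-9β,13-epidioxy-8(17)-ene
Product: 22 methyl (9S,13S)-9,13-epidioxy-8(17)-en-15-oate with 2α,6α,19,16-tetrakis-OTBS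
Conditions: CH2=C(OMe)OTBS (3 equiv), TMSOTf (0.3 equiv), CH2Cl2, −78 °C
Reagents that add atoms: 1-(tert-butyldimethylsilyloxy)-1-methoxyethene (C=C(OC)O[Si](C)(C)C(C)(C)C)
Why: Mukaiyama-type addition to a peroxycarbenium ion: TMSOTf ionises the anomeric methoxy group and the ketene acetal attacks the 1,2-dioxan-3-ylium ion axially on the half-chair that keeps quaternary C10 equatorial and C8 axial on the dioxane (the other half-chair drives C12 and the peroxide oxygen into the C1 methylene), so CH2CO2Me ends cis to C10 and trans to C8, which is the (13S) configuration.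

Step 15
Reactants: 22 tetrakis-TBS peroxy ester
Product: 24 CNP0262224.1 (target), via tetrol methyl ester 23 (not isolated)
Conditions: HF·pyridine, pyridine, THF, 0 °C → rt
Reagents that add atoms: none
Why: Fluoride desilylation frees all four alcohols and the C16 primary alcohol lactonises onto the C15 methyl ester under the mildly acidic conditions (5-exo, Thorpe–Ingold assisted), which avoids any base that could open the β-peroxy lactone by retro-oxa-Michael reaction.

**Compound list**
1 | 2-methylcyclohexane-1,3-dione | CC1C(=O)CCCC1=O | starting material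
2 | methyl 5-methoxy-3-oxopentanoate | COCCC(=O)CC(=O)OC | starting material
3 | methyl 3-oxopent-4-enoate (Nazarov's reagent) | C=CC(=O)CC(=O)OC | intermediate
4 | methyl 5-(1-methyl-2,6-dioxocyclohexyl)-3-oxopentanoate | COC(=O)CC(=O)CCC1(C)C(=O)CCCC1=O | intermediate
5 | methyl (4aS)-4a-methyl-2,5-dioxo-2,3,4,4a,5,6,7,8-octahydronaphthalene-1-carboxylate (C3 ketone, C4=C5, C9 ketone, 10β-CH3) | C1CCC2=C(C(=O)OC)C(=O)CC[C@]2(C)C1=O | intermediate
6 | diketo ester: 3,9-dioxo, 5-ene, 4α-CH3, 4β-CO2Me, 8-CH3 (both C8 epimers), 10β-CH3 | CC1CC=C2[C@@](C)(C(=O)OC)C(=O)CC[C@]2(C)C1=O | intermediate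
7 | C3 enol triflate: 3-OTf, 2,5-diene, 9-ketone, otherwise as 6 | CC1CC=C2[C@@](C)(C(=O)OC)C(OS(=O)(=O)C(F)(F)F)=CC[C@]2(C)C1=O | intermediate
8 | 2,5-diene 9-ketone ester, otherwise as 6 | CC1CC=C2[C@@](C)(C(=O)OC)C=CC[C@]2(C)C1=O | intermediate
9 | 2,5,8-triene with 9-OTf, 8-CH3, 4α-CH3, 4β-CO2Me, 10β-CH3 | CC=1CC=C2[C@@](C)(C(=O)OC)C=CC[C@]2(C)C=1OS(=O)(=O)C(F)(F)F | intermediate
10 | 2α,6α-bis(boranyl) adduct of 9 (5α-H) | CC=1C[C@H](B)[C@H]2[C@@](C)(C(=O)OC)C[C@H](B)C[C@]2(C)C=1OS(=O)(=O)C(F)(F)F | intermediate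
11 | 2α,6α-diol ester: 5α-H trans-decalin, 8-ene, 9-OTf, 4β-CO2Me | CC=1C[C@H](O)[C@H]2[C@@](C)(C(=O)OC)C[C@H](O)C[C@]2(C)C=1OS(=O)(=O)C(F)(F)F | intermediate
12 | 2α,6α,19-triol, 8-ene, 9-OTf | CC=1C[C@H](O)[C@H]2[C@@](C)(CO)C[C@H](O)C[C@]2(C)C=1OS(=O)(=O)C(F)(F)F | intermediate
13 | 2α,6α,19-tris-OTBS, 8-ene, 9-OTf | CC=1C[C@H](O[Si](C)(C)C(C)(C)C)[C@H]2[C@@](C)(CO[Si](C)(C)C(C)(C)C)C[C@H](O[Si](C)(C)C(C)(C)C)C[C@]2(C)C=1OS(=O)(=O)C(F)(F)F | intermediate
14 | methyl 2-((tert-butyldimethylsilyl)oxy)acetate | COC(=O)CO[Si](C)(C)C(C)(C)C | starting material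
15 | 1-(((tert-butyldimethylsilyl)oxy)methyl)cyclopropan-1-ol | OC1(CO[Si](C)(C)C(C)(C)C)CC1 | intermediate
16 | 8-ene 13-ketone: C9–CH2CH2–C(=O)–CH2OTBS, 2α,6α,19-tris-OTBS | CC=1C[C@H](O[Si](C)(C)C(C)(C)C)[C@H]2[C@@](C)(CO[Si](C)(C)C(C)(C)C)C[C@H](O[Si](C)(C)C(C)(C)C)C[C@]2(C)C=1CCC(=O)CO[Si](C)(C)C(C)(C)C | intermediate
17 | 13,13-bis(hydroperoxide) of 16 | CC=1C[C@H](O[Si](C)(C)C(C)(C)C)[C@H]2[C@@](C)(CO[Si](C)(C)C(C)(C)C)C[C@H](O[Si](C)(C)C(C)(C)C)C[C@]2(C)C=1CCC(OO)(OO)CO[Si](C)(C)C(C)(C)C | intermediate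
18 | 8α,9α-epoxide of 17 (8β-CH3, C11 β) | C[C@@]13C[C@H](O[Si](C)(C)C(C)(C)C)[C@H]2[C@@](C)(CO[Si](C)(C)C(C)(C)C)C[C@H](O[Si](C)(C)C(C)(C)C)C[C@]2(C)[C@]1(CCC(OO)(OO)CO[Si](C)(C)C(C)(C)C)O3 | intermediate
19 | 9β,13-epidioxy-13-hydroperoxy-8α-ol (8β-CH3, C11 α; C13 anomers) | C[C@@]1(O)C[C@H](O[Si](C)(C)C(C)(C)C)[C@H]2[C@@](C)(CO[Si](C)(C)C(C)(C)C)C[C@H](O[Si](C)(C)C(C)(C)C)C[C@]2(C)[C@]12CCC(OO)(CO[Si](C)(C)C(C)(C)C)OO2 | intermediate
20 | 9β,13-epidioxy-13-methoxy-8α-ol (C13 anomers) | C[C@@]1(O)C[C@H](O[Si](C)(C)C(C)(C)C)[C@H]2[C@@](C)(CO[Si](C)(C)C(C)(C)C)C[C@H](O[Si](C)(C)C(C)(C)C)C[C@]2(C)[C@]12CCC(OC)(CO[Si](C)(C)C(C)(C)C)OO2 | intermediate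
21 | 9β,13-epidioxy-13-methoxy-8(17)-ene (C13 anomers) | C=C1C[C@H](O[Si](C)(C)C(C)(C)C)[C@H]2[C@@](C)(CO[Si](C)(C)C(C)(C)C)C[C@H](O[Si](C)(C)C(C)(C)C)C[C@]2(C)[C@]12CCC(OC)(CO[Si](C)(C)C(C)(C)C)OO2 | intermediate
22 | methyl (9S,13S)-9,13-epidioxy-2α,6α,19,16-tetrakis-OTBS-labd-8(17)-en-15-oate | C=C1C[C@H](O[Si](C)(C)C(C)(C)C)[C@H]2[C@@](C)(CO[Si](C)(C)C(C)(C)C)C[C@H](O[Si](C)(C)C(C)(C)C)C[C@]2(C)[C@]12CC[C@](CC(=O)OC)(CO[Si](C)(C)C(C)(C)C)OO2 | intermediate
23 | methyl (9S,13S)-9,13-epidioxy-2α,6α,19,16-tetrahydroxylabd-8(17)-en-15-oate | C=C1C[C@H](O)[C@H]2[C@@](C)(CO)C[C@H](O)C[C@]2(C)[C@]12CC[C@](CC(=O)OC)(CO)OO2 | intermediate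
24 | CNP0262224.1: (9S,13S)-9,13-epidioxy-2α,6α,19-trihydroxylabd-8(17)-en-15,16-olide | C=C1C[C@H](O)[C@H]2[C@@](C)(CO)C[C@H](O)C[C@]2(C)[C@]12CC[C@]1(COC(=O)C1)OO2 | target

**Totals and risks**

Total step count: 15. Longest linear sequence: 14 steps (steps 1–8 and 10–15; step 9 is a one-step branch).

The three steps most likely to fail:

Step 10. The enol triflate is tetrasubstituted and flanked by a quaternary carbon, so transmetalation and reductive elimination may lose to β-hydride elimination of the palladium homoenolate. The fallback sets out from 15 (partner 13 unchanged) and comes back at 16, and replaces the palladium homoenolate made in the flask by an isolable boron homoenolate. Oxidative ring opening of 15 (Pd(OAc)2, pyridine, O2) gives 1-((tert-butyldimethylsilyl)oxy)but-3-en-2-one F1. Copper-catalysed conjugate borylation (CuCl, NaOtBu, a bisphosphine, B2pin2, MeOH) gives 1-((tert-butyldimethylsilyl)oxy)-4-(4,4,5,5-tetramethyl-1,3,2-dioxaborolan-2-yl)butan-2-one F2. KHF2 converts it into potassium trifluoro[4-((tert-butyldimethylsilyl)oxy)-3-oxobutyl]borate F3. An sp3–sp2 Suzuki–Miyaura coupling of F3 with 13 (Pd(OAc)2, RuPhos, Cs2CO3, toluene–water) then gives 16.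

Step 12. The epoxide may rearrange (semipinacol) or open without clean inversion before the hydroperoxide closes, and the peroxyketal exchange may stall. The fallback sets out from 17 and comes back at 21, and uses an iodonium ion in place of the epoxide. N-Iodosuccinimide puts iodine on the α face and the hydroperoxide closes anti at C9 to give the 8α-iodo-9β,13-epidioxy-13-hydroperoxide F4. PPTS/MeOH exchange gives the 8α-iodo-13-methoxy peroxyketal F5. Elimination with DBU, in which only the C17 methyl offers an anti-periplanar hydrogen to the equatorial C–I bond, gives 21 directly, so step 13 is not needed.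

Step 14. The Lewis acid may ionise the tertiary allylic C9–O bond, the exocyclic alkene may trap the cation, or the facial selectivity at C13 may be low. The fallback sets out from 21 and comes back at 22, and closes the dioxane by a peroxy-Michael addition instead. Mild aqueous acid (PPTS, THF–H2O) hydrolyses 21 to the peroxy-hemiketal 9β,13-epidioxy-13-ol F6, which is in equilibrium with the C9 hydroperoxide/C13 ketone. Horner–Wadsworth–Emmons olefination with trimethyl phosphonoacetate and LiN(SiMe3)2 gives the 9β-hydroperoxy 13(14)-enoate F7. Amine-catalysed 6-exo oxa-Michael addition (Et2NH, CF3CH2OH) closes the ring to 22. The C13 epimers are separated and the unwanted one is re-equilibrated through the reversible retro-Michael reaction.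

**Further compounds**
F1 | step 10 | 1-((tert-butyldimethylsilyl)oxy)but-3-en-2-one | C=CC(=O)CO[Si](C)(C)C(C)(C)C
F2 | step 10 | 1-((tert-butyldimethylsilyl)oxy)-4-(4,4,5,5-tetramethyl-1,3,2-dioxaborolan-2-yl)butan-2-one | CC1(C)OB(CCC(=O)CO[Si](C)(C)C(C)(C)C)OC1(C)C
F3 | step 10 | potassium trifluoro[4-((tert-butyldimethylsilyl)oxy)-3-oxobutyl]borate | [K+].F[B-](F)(F)CCC(=O)CO[Si](C)(C)C(C)(C)C
F4 | step 12 | 8α-iodo-9β,13-epidioxy-13-hydroperoxide (8β-CH3; C13 anomers; tris-OTBS decalin, 16-OTBS) | C[C@@]1(I)C[C@H](O[Si](C)(C)C(C)(C)C)[C@H]2[C@@](C)(CO[Si](C)(C)C(C)(C)C)C[C@H](O[Si](C)(C)C(C)(C)C)C[C@]2(C)[C@]12CCC(OO)(CO[Si](C)(C)C(C)(C)C)OO2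
F5 | step 12 | 8α-iodo-9β,13-epidioxy-13-methoxy compound (C13 anomers) | C[C@@]1(I)C[C@H](O[Si](C)(C)C(C)(C)C)[C@H]2[C@@](C)(CO[Si](C)(C)C(C)(C)C)C[C@H](O[Si](C)(C)C(C)(C)C)C[C@]2(C)[C@]12CCC(OC)(CO[Si](C)(C)C(C)(C)C)OO2
F6 | step 14 | 9β,13-epidioxy-13-ol peroxy-hemiketal, 8(17)-ene (C13 anomers) | C=C1C[C@H](O[Si](C)(C)C(C)(C)C)[C@H]2[C@@](C)(CO[Si](C)(C)C(C)(C)C)C[C@H](O[Si](C)(C)C(C)(C)C)C[C@]2(C)[C@]12CCC(O)(CO[Si](C)(C)C(C)(C)C)OO2
F7 | step 14 | methyl 9β-hydroperoxy-8(17),13(14)-dien-15-oate (E/Z mixture; 16-OTBS) | C=C1C[C@H](O[Si](C)(C)C(C)(C)C)[C@H]2[C@@](C)(CO[Si](C)(C)C(C)(C)C)C[C@H](O[Si](C)(C)C(C)(C)C)C[C@]2(C)[C@]1(OO)CCC(=CC(=O)OC)CO[Si](C)(C)C(C)(C)C
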